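**Strategy**

Prostanoid numbering is used (ring C8–C12, ketone C9, chlorine on C10, acetoxy carbinol C12). The ring is a 4-oxygenated cyclopent-2-enone whose tertiary C12–O carbon lies β to the C9 carbonyl across C8: the signature of a Piancatelli-type 4π closure. Everything rests on cutting C9–C10 and C8–C12, which gives an acetyl-anion unit (C8–C9) and a β,β-dichlorovinyl ketone (C10–C12 plus the octenyl chain). In one flask a Stille coupling with a 1-ethoxyvinylstannane makes C9–C10, keeping one chlorine on C10, and a chiral Brønsted acid closes the enol-ether carbon C8 onto the C12 ketone, setting C12. Aldol condensation with a (Z)-enal and acetylation complete the target.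

Key step: step 4

Assumption: the sense of induction of the chiral acid in step 4 cannot be fixed on paper; the (R)-configured catalyst is written, and its mirror image is to be used if a first run shows that it delivers the enantiomeric ring.
Assumption: methyl 7-hydroxyhept-5-ynoate (13) is taken as commercially available.

**Route**

Step 1
Reactants: 1 (Z)-non-3-en-1-ol
Product: 2 (Z)-non-3-enoic acid
Conditions: CrO3, H2SO4, H2O, acetone, 0 °C
Reagents that add atoms: water, O
Why: Jones oxidation takes the primary alcohol through the aldehyde hydrate to the acid, and homoallylic (Z)-alkenols should give β,γ-unsaturated acids under these cold acidic conditions without double-bond migration.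

Step 2
Reactants: 2 (Z)-non-3-enoic acid
Product: 3 (Z)-N-methoxy-N-methylnon-3-enamide
Conditions: MeNH(OMe)·HCl, EDC·HCl, HOBt (cat.), N-methylmorpholine, CH2Cl2, 0 °C to rt
Reagents that add atoms: N,O-dimethylhydroxylamine hydrochloride, CNOC.Cl
Why: Carbodiimide amide coupling (Weinreb amide synthesis) runs near neutrality, so the skipped (Z)-alkene should stay out of conjugation.

Step 3
Reactants: 3 (Z)-N-methoxy-N-methylnon-3-enamide; 4 (Z)-1,2-dichloroethene
Product: 8 (Z)-1,1-dichloroundeca-1,5-dien-3-one, via lithium chloroacetylide 5 (not isolated), via tetrahedral lithium adduct 6 (not isolated), via chloroynone 7 (not isolated)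
Conditions: 4, MeLi (2 equiv), Et2O, 0 °C; then 3, THF, −78 to −20 °C; then HCl (2 M in Et2O, excess), −20 °C to rt
Reagents that add atoms: hydrogen chloride, Cl
Why: MeLi turns 4 into lithium chloroacetylide by elimination of LiCl and deprotonation, the acetylide adds once to the Weinreb amide because the chelated adduct 6 persists, and anhydrous HCl then releases chloroynone 7 (trapping the liberated amine as its hydrochloride) and adds to it in conjugate fashion (hydrochlorination of an ynone), placing the second chlorine on the β-carbon.

Step 4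
Reactants: 8 (Z)-1,1-dichloroundeca-1,5-dien-3-one; 9 tributyl(1-ethoxyvinyl)stannane
Product: 12 (4S)-2-chloro-4-hydroxy-4-[(Z)-oct-2-en-1-yl]cyclopent-2-en-1-one, via ethoxy trienone 10 (not isolated), via ethoxycyclopentadienol 11 (not isolated)
Conditions: Pd2(dba)3 (2.5 mol%), AsPh3 (10 mol%), toluene, 45 °C; then 4 Å MS, (R)-3,3′-bis(2,4,6-triisopropylphenyl)-BINOL N-triflylphosphoramide (15 mol%), −20 to 0 °C; then 1 M HCl (aq), THF, 0 °C
Reagents that add atoms: water, O
Why: Proposed new method: zerovalent palladium inserts into one C–Cl bond of the vinylogous acid chloride 8, and transmetalation from tin followed by reductive elimination (Stille coupling) makes C9–C10 while the second chlorine stays on C10; the chiral acid then protonates the C12 carbonyl of 10 to a 2-ethoxy-3-chloro-5-hydroxypentadienyl cation whose 4π-conrotatory electrocyclization makes C8–C12, and proton loss gives dienol ether 11, which aqueous acid hydrolyses to the enone. The closest known reactions are the Piancatelli rearrangement, whose ring-forming event is the same closure of a 2,5-dioxygenated pentadienyl cation, and the chiral phosphoric acid and N-triflylphosphoramide catalysed aza-Piancatelli and Nazarov cyclizations; such a closure has not been run on an acyclic alkoxy-dienone made in the same flask by cross-coupling. The cyclopentene ring closes by this 4π electrocyclization, formally a 5-(enolendo)-exo-trig aldol addition of the enol ether to the ketone. C12 is the only new stereocentre and is set by the sense of conrotation that the chiral phosphoramide anion, hydrogen-bonded to the C12 hydroxyl of the cation, imposes. The step needs mono-coupling, which one equivalent of stannane and the deactivating alkoxyvinyl donor introduced by the first coupling should secure, and attack through C8 and not C13, which the preformed enol ether secures without any enolisation. The geometric isomer of 10 that holds C9 away from C12 should equilibrate through the same O-protonated cation, because chlorine lone-pair donation at C10 lowers the barrier to rotation about C10–C11.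

Step 5
Reactants: 13 methyl 7-hydroxyhept-5-ynoate
Product: 14 methyl (Z)-7-hydroxyhept-5-enoate
Conditions: H2 (1 atm), Pd/CaCO3 poisoned with Pb(OAc)2 (Lindlar catalyst), quinoline, EtOAc, rt
Reagents that add atoms: none
Why: Lindlar semi-hydrogenation adds hydrogen syn to the alkyne and stops at the alkene, which sets the (5Z) geometry.

Step 6
Reactants: 14 methyl (Z)-7-hydroxyhept-5-enoate
Product: 15 methyl (Z)-7-oxohept-5-enoate
Conditions: Dess–Martin periodinane, pyridine, CH2Cl2, 0 °C
Reagents that add atoms: none
Why: Dess–Martin oxidation of the allylic alcohol under pyridine buffering at 0 °C should give the (Z)-enal without the free acid that would isomerise it to the (E)-enal, and 15 is used at once.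

Step 7
Reactants: 12 (4S)-2-chloro-4-hydroxy-4-[(Z)-oct-2-en-1-yl]cyclopent-2-en-1-one; 15 methyl (Z)-7-oxohept-5-enoate
Product: 17 methyl (5Z)-7-[(5S)-3-chloro-5-hydroxy-5-[(Z)-oct-2-en-1-yl]-2-oxocyclopent-3-en-1-yl]-7-hydroxyhept-5-enoate, via dilithium alkoxide–enolate 16 (not isolated)
Conditions: LiN(i-Pr)2 (2.2 equiv), THF, −78 °C (12 added to the base); then 15, −78 °C; AcOH, −78 °C
Reagents that add atoms: none
Why: Two equivalents of base give the alkoxide–enolate dianion (only C8 carries acidic hydrogens), which cannot open by retro-aldol and adds 1,2 to the enal in a lithium aldol reaction; the new centres at C7 and C8 are left uncontrolled because both become sp2 in step 8.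

Step 8
Reactants: 17 methyl (5Z)-7-[(5S)-3-chloro-5-hydroxy-5-[(Z)-oct-2-en-1-yl]-2-oxocyclopent-3-en-1-yl]-7-hydroxyhept-5-enoate
Product: 19 methyl (5Z,7E,12R,14Z)-12-acetoxy-10-chloro-9-oxoprosta-5,7,10,14-tetraenoate (CNP0248978.4), via diacetate 18 (not isolated)
Conditions: Ac2O, DMAP, Et3N, CH2Cl2, 0 °C to rt
Reagents that add atoms: acetic anhydride, CC(=O)OC(C)=O
Why: DMAP-catalysed acetylation esterifies both hydroxyls and the C7 acetate is then expelled from the C8 enolate (E1cB elimination) to give the conjugated alkylidene, expected mainly as the (7E) isomer, whereas loss of the C12 acetate would create an antiaromatic cyclopentadienone and should not compete; C12 is untouched.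

**Compound list**

1 | (Z)-non-3-en-1-ol | CCCCC/C=C\CCO | starting material
2 | (Z)-non-3-enoic acid | CCCCC/C=C\CC(=O)O | intermediate
3 | (Z)-N-methoxy-N-methylnon-3-enamide | CCCCC/C=C\CC(=O)N(C)OC | intermediate
4 | (Z)-1,2-dichloroethene | Cl/C=C\Cl | starting material
5 | lithium chloroacetylide | [Li]C#CCl | intermediate (not isolated)
6 | lithium (Z)-1-chloro-3-[methoxy(methyl)amino]undec-5-en-1-yn-3-olate (tetrahedral adduct, racemic at C3) | CCCCC/C=C\CC(O[Li])(C#CCl)N(C)OC | intermediate (not isolated)
7 | (Z)-1-chloroundec-5-en-1-yn-3-one | ClC#CC(=O)C/C=C\CCCCC | intermediate (not isolated)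
8 | (Z)-1,1-dichloroundeca-1,5-dien-3-one | ClC(Cl)=CC(=O)C/C=C\CCCCC | intermediate
9 | tributyl(1-ethoxyvinyl)stannane | CCCC[Sn](CCCC)(CCCC)C(=C)OCC | starting material
10 | (3E,7Z)-3-chloro-2-ethoxytrideca-1,3,7-trien-5-one (formed together with its 3Z isomer) | C=C(OCC)/C(Cl)=C\C(=O)C/C=C\CCCCC | intermediate (not isolated)
11 | (1S)-3-chloro-4-ethoxy-1-[(Z)-oct-2-en-1-yl]cyclopenta-2,4-dien-1-ol | CCCCC/C=C\C[C@@]1(O)C=C(Cl)C(OCC)=C1 | intermediate (not isolated)
12 | (4S)-2-chloro-4-hydroxy-4-[(Z)-oct-2-en-1-yl]cyclopent-2-en-1-one | CCCCC/C=C\C[C@@]1(O)C=C(Cl)C(=O)C1 | intermediate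
13 | methyl 7-hydroxyhept-5-ynoate | COC(=O)CCCC#CCO | starting material
14 | methyl (Z)-7-hydroxyhept-5-enoate | COC(=O)CCC/C=C\CO | intermediate
15 | methyl (Z)-7-oxohept-5-enoate | COC(=O)CCC/C=C\C=O | intermediate
16 | dilithium alkoxide–enolate of 12 (lithium on the C12 oxygen and on the C9 enolate oxygen, C8=C9 double bond) | CCCCC/C=C\C[C@@]1(O[Li])C=C(Cl)C(O[Li])=C1 | intermediate (not isolated)
17 | methyl (5Z)-7-[(5S)-3-chloro-5-hydroxy-5-[(Z)-oct-2-en-1-yl]-2-oxocyclopent-3-en-1-yl]-7-hydroxyhept-5-enoate (mixture of diastereomers at C7 and C8) | CCCCC/C=C\C[C@@]1(O)C=C(Cl)C(=O)C1C(O)/C=C\CCCC(=O)OC | intermediate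
18 | diacetate of 17 (acetates on the C7 and C12 oxygens) | CCCCC/C=C\C[C@@]1(OC(C)=O)C=C(Cl)C(=O)C1C(OC(C)=O)/C=C\CCCC(=O)OC | intermediate (not isolated)
19 | methyl (5Z,7E,12R,14Z)-12-acetoxy-10-chloro-9-oxoprosta-5,7,10,14-tetraenoate, i.e. methyl (5Z)-7-[(5R)-5-acetoxy-3-chloro-5-[(Z)-oct-2-en-1-yl]-2-oxocyclopent-3-en-1-ylidene]hept-5-enoate with (E) exocyclic alkene | CCCCC/C=C\C[C@@]1(OC(C)=O)C=C(Cl)C(=O)/C1=C/C=C\CCCC(=O)OC | target

**Count and risks**

Total step count: 8. Longest linear sequence: 6 steps (steps 1, 2, 3, 4, 7 and 8).

Steps most likely to fail: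

Step 4. The chiral acid may discriminate poorly between the two senses of conrotation and give low enantiomeric purity. A second coupling may occur at C10. The enol ether may be hydrolysed before ring closure, after which enolisation toward C13 competes. Fallback, from 8 and back at 12: the Stille coupling of 8 with 9 is run as a separate step and trienone 10 is isolated. BF3·OEt2 (1 equiv) in CH2Cl2 at −78 °C followed by aqueous acid, an intramolecular Mukaiyama-type addition of the enol ether to the ketone, should give racemic 2-chloro-4-hydroxy-4-[(Z)-oct-2-en-1-yl]cyclopent-2-en-1-one F1. Preparative chromatography on a chiral stationary phase then separates 12 from (4R)-2-chloro-4-hydroxy-4-[(Z)-oct-2-en-1-yl]cyclopent-2-en-1-one F2.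

Step 7. The lithium alkoxide of 12 may open by retro-aldol before the second deprotonation, which would erode the configuration at C12. Dianion formation may be incomplete, and 15 may isomerise from (Z) to (E) under the basic conditions. Fallback, from 12 and back at 17: the tertiary hydroxyl is silylated with N-(trimethylsilyl)imidazole to (4S)-2-chloro-4-[(Z)-oct-2-en-1-yl]-4-(trimethylsilyloxy)cyclopent-2-en-1-one F3. Its monoenolate (LiN(i-Pr)2, 1.1 equiv, THF, −78 °C) is added to 15 to give methyl (5Z)-7-[(5S)-3-chloro-5-[(Z)-oct-2-en-1-yl]-2-oxo-5-(trimethylsilyloxy)cyclopent-3-en-1-yl]-7-hydroxyhept-5-enoate F4. Citric acid in MeOH at 0 °C then removes the silyl group and gives 17.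

Step 3. Lithium chloroacetylide may decompose before it adds, 3 may be enolised at its doubly activated C2 methylene, and the skipped (Z)-alkene may migrate into conjugation during the strongly acidic one-pot hydrochlorination. Fallback, from 3 and back at 8: HC≡CMgBr (THF, −20 °C) converts 3 into (Z)-undec-5-en-1-yn-3-one F5. NCS with catalytic AgOAc in acetone chlorinates the terminal alkyne to chloroynone 7, which is isolated in this variant. LiCl in AcOH at rt then adds HCl under buffered conditions to give 8.

Further compounds
F1 | step 4 | racemic 2-chloro-4-hydroxy-4-[(Z)-oct-2-en-1-yl]cyclopent-2-en-1-one | CCCCC/C=C\CC1(O)C=C(Cl)C(=O)C1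
F2 | step 4 | (4R)-2-chloro-4-hydroxy-4-[(Z)-oct-2-en-1-yl]cyclopent-2-en-1-one | CCCCC/C=C\C[C@]1(O)C=C(Cl)C(=O)C1
F3 | step 7 | (4S)-2-chloro-4-[(Z)-oct-2-en-1-yl]-4-(trimethylsilyloxy)cyclopent-2-en-1-one | CCCCC/C=C\C[C@@]1(O[Si](C)(C)C)C=C(Cl)C(=O)C1
F4 | step 7 | methyl (5Z)-7-[(5S)-3-chloro-5-[(Z)-oct-2-en-1-yl]-2-oxo-5-(trimethylsilyloxy)cyclopent-3-en-1-yl]-7-hydroxyhept-5-enoate | CCCCC/C=C\C[C@@]1(O[Si](C)(C)C)C=C(Cl)C(=O)C1C(O)/C=C\CCCC(=O)OC
F5 | step 3 | (Z)-undec-5-en-1-yn-3-one | C#CC(=O)C/C=C\CCCCC
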